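**Plan**

- Retrosynthesis: ring C is cut at O1–C2 (intramolecular Mitsunobu etherification), then the open chain at C2–C3 and at C3–O. This leads back to a ring A diazomethyl ketone, 4-methoxybenzyl alcohol and vanillin acetate. The diazo carbon derives from the acetyl group of 2,4,6-trihydroxyacetophenone, and the C6 1,1-dimethylallyl group from a Claisen rearrangement of a prenyl ether.
- Enabling feature: C3 of ring C bears an oxygen, the C4 carbonyl carbon attached to ring A, and C2, the oxygenated benzylic carbon attached to ring B. C3 can therefore enter as a carbene carbon that takes up an O–H partner and an aldehyde in one operation.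
- Forward order: ring A is bought and functionalised (steps 1–6), ring B is attached through C3 and C2 in step 7, and ring C closes last in step 9, followed by deprotection.
- Stereochemistry: a chiral zirconium–BINOL Lewis acid in step 7 fixes C3 (R) and the syn carbinol; SN2 inversion of that carbinol in the Mitsunobu closure gives C2 (R), trans to C3.

Key step: step 7

Assumption: the sense of induction of the zirconium–BINOL catalyst with this ylide must be found by experiment; the (S)-ligand is written, and its antipode is used if the (2S) aldol predominates.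

**Route**

Step 1
Reactants: 1 2,4,6-trihydroxyacetophenone
Product: 2 1-[2,6-dihydroxy-4-(methoxymethoxy)phenyl]ethanone
Conditions: MOMCl (1.05 equiv), iPr2NEt (1.1 equiv), THF, 0 °C
Reagents that add atoms: chloromethyl methyl ether, COCCl
Why: Williamson-type MOM protection, in which the 4-hydroxyl, para to the acyl group, is the most acidic and is not hydrogen-bonded to the carbonyl, so one equivalent of electrophile should react there first.

Step 2
Reactants: 2 1-[2,6-dihydroxy-4-(methoxymethoxy)phenyl]ethanone; 3 prenyl bromide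
Product: 4 1-[2-hydroxy-4-(methoxymethoxy)-6-(3-methylbut-2-enyloxy)phenyl]ethanone
Conditions: K2CO3 (1.5 equiv), acetone, reflux
Reagents that add atoms: none
Why: Williamson ether synthesis on one of two equivalent ortho phenols, after which the remaining hydroxyl is locked in a hydrogen bond to the ketone and should resist a second alkylation.

Step 3
Reactants: 4 1-[2-hydroxy-4-(methoxymethoxy)-6-(3-methylbut-2-enyloxy)phenyl]ethanone
Product: 5 1-[2,6-dihydroxy-4-(methoxymethoxy)-3-(2-methylbut-3-en-2-yl)phenyl]ethanone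
Conditions: PhNEt2, 200 °C, sealed tube, Ar
Reagents that add atoms: none
Why: Aromatic Claisen rearrangement ([3,3]-sigmatropic) with allylic inversion, in which the acetyl-bearing ortho carbon is blocked so the allyl unit can only reach the carbon between the ether oxygen and the MOM-bearing carbon, while the basic solvent speeds enolisation of the ortho-dienone and so should suppress a following Cope shift and acid-induced ring closure onto the alkene.

Step 4
Reactants: 5 1-[2,6-dihydroxy-4-(methoxymethoxy)-3-(2-methylbut-3-en-2-yl)phenyl]ethanone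
Product: 6 1-[2-hydroxy-4-(methoxymethoxy)-3-(2-methylbut-3-en-2-yl)-6-(triisopropylsilyloxy)phenyl]ethanone
Conditions: TIPSCl (1.1 equiv), imidazole (2.5 equiv), DMF, 0 °C → rt
Reagents that add atoms: triisopropylsilyl chloride, CC(C)[Si](Cl)(C(C)C)C(C)C
Why: Silyl ether formation, selective for the hydroxyl next to the aromatic C–H because the other hydroxyl is wedged between the acetyl group and the quaternary carbon and should be out of reach of the bulky silyl chloride.

Step 5
Reactants: 6 1-[2-hydroxy-4-(methoxymethoxy)-3-(2-methylbut-3-en-2-yl)-6-(triisopropylsilyloxy)phenyl]ethanone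
Product: 7 1-[2,4-bis(methoxymethoxy)-3-(2-methylbut-3-en-2-yl)-6-(triisopropylsilyloxy)phenyl]ethanone
Conditions: NaH (1.2 equiv), THF, 0 °C; MOMCl (1.5 equiv), 0 °C → rt
Reagents that add atoms: chloromethyl methyl ether, COCCl
Why: MOM protection through the sodium phenoxide (Williamson type), in which the small and highly electrophilic chloride should still reach the hindered oxygen once deprotonation has broken the hydrogen bond; DMF is avoided because NaH in DMF cleaves aryl silyl ethers.

Step 6
Reactants: 7 1-[2,4-bis(methoxymethoxy)-3-(2-methylbut-3-en-2-yl)-6-(triisopropylsilyloxy)phenyl]ethanone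
Product: 9 2-diazo-1-[2,4-bis(methoxymethoxy)-3-(2-methylbut-3-en-2-yl)-6-(triisopropylsilyloxy)phenyl]ethanone, via trifluoroacetyl diketone 8 (not isolated)
Conditions: LiN(SiMe3)2 (1.1 equiv), THF, −78 °C; CF3CO2CH2CF3 (1.2 equiv); sat. aq NH4Cl; then 4-acetamidobenzenesulfonyl azide (1.5 equiv), Et3N (1.5 equiv), H2O (1 equiv), MeCN, rt
Reagents that add atoms: 2,2,2-trifluoroethyl trifluoroacetate, O=C(OCC(F)(F)F)C(F)(F)F (atoms kept in 8 only); 4-acetamidobenzenesulfonyl azide, CC(=O)Nc1ccc(cc1)S(=O)(=O)N=[N+]=[N-]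
Why: Danheiser detrifluoroacetylative diazo transfer (Claisen-type trifluoroacetylation of the kinetic methyl ketone enolate, then Regitz diazo transfer with loss of the trifluoroacetyl group), which activates a simple aryl methyl ketone that would not accept a diazo group directly.

Step 7
Reactants: 9 2-diazo-1-[2,4-bis(methoxymethoxy)-3-(2-methylbut-3-en-2-yl)-6-(triisopropylsilyloxy)phenyl]ethanone; 10 4-methoxybenzyl alcohol; 11 vanillin acetate
Product: 13 (2R,3S)-3-(4-acetoxy-3-methoxyphenyl)-3-hydroxy-2-(4-methoxybenzyloxy)-1-[2,4-bis(methoxymethoxy)-3-(2-methylbut-3-en-2-yl)-6-(triisopropylsilyloxy)phenyl]propan-1-one, via protic oxonium ylide 12 (not isolated)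
Conditions: Rh2(OAc)4 (2 mol %), Zr(OnBu)4/(S)-3,3'-diiodo-BINOL (1:1, 15 mol %), 4 Å MS, CH2Cl2, 0 °C; 11 (1.5 equiv) in the flask, 9 and 10 (1.2 equiv) added over 2 h
Reagents that add atoms: none
Why: Proposed new method: Rh2(OAc)4 decomposes 9 to an electrophilic rhodium carbenoid at the future C3, the hydroxyl oxygen of 10 adds to give the protic oxonium ylide 12 (an α-alkoxy enol equivalent), and this adds to aldehyde 11 held on the chiral zirconium–BINOL complex faster than it collapses by 1,2-proton shift, so that the C3–O and C2–C3 bonds form in one operation. The closest known reaction is the Rh2(OAc)4/zirconium–BINOL co-catalysed coupling of aryldiazoacetates, benzylic alcohols and aryl aldehydes to α-alkoxy-β-hydroxy esters; the extension is to a terminal aryl diazomethyl ketone, a class known to undergo the parent O–H insertion. No ring is closed. The configuration at C2 of the propanone (later C3 of the chromanone) should be set by the BINOL ligand, which exposes one face of the bound aldehyde to one face of the enol, and the syn relation to the C3 carbinol should follow from a closed, metal-bridged transition state of the Z-configured enol, in which ether and enol oxygens lie cis. The step needs aldol trapping to win over O–H insertion and over attack of the ortho ether oxygens on the carbenoid; the electron-poor acetoxy aldehyde used in excess and pre-complexed to zirconium, slow addition of 9, the bulky TIPS ether and the twist of the 2,6-disubstituted aroyl group out of the ring plane serve this purpose. Only the α-centre has to be delivered faithfully, since the carbinol centre is inverted or, if necessary, reset in the ring closure.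

Step 8
Reactants: 13 (2R,3S)-3-(4-acetoxy-3-methoxyphenyl)-3-hydroxy-2-(4-methoxybenzyloxy)-1-[2,4-bis(methoxymethoxy)-3-(2-methylbut-3-en-2-yl)-6-(triisopropylsilyloxy)phenyl]propan-1-one
Product: 14 (2R,3S)-3-(4-acetoxy-3-methoxyphenyl)-3-hydroxy-1-[6-hydroxy-2,4-bis(methoxymethoxy)-3-(2-methylbut-3-en-2-yl)phenyl]-2-(4-methoxybenzyloxy)propan-1-one
Conditions: Bu4NF (1.1 equiv), AcOH (1.1 equiv), THF, 0 °C
Reagents that add atoms: none
Why: Fluoride-mediated cleavage of an aryl silyl ether, buffered with acetic acid so that the medium stays non-basic and retro-aldol cleavage, epimerisation next to the ketone and loss of the aryl acetate should be avoided.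

Step 9
Reactants: 14 (2R,3S)-3-(4-acetoxy-3-methoxyphenyl)-3-hydroxy-1-[6-hydroxy-2,4-bis(methoxymethoxy)-3-(2-methylbut-3-en-2-yl)phenyl]-2-(4-methoxybenzyloxy)propan-1-one
Product: 15 (2R,3R)-2-(4-acetoxy-3-methoxyphenyl)-5,7-bis(methoxymethoxy)-3-(4-methoxybenzyloxy)-6-(2-methylbut-3-en-2-yl)chroman-4-one
Conditions: PPh3 (1.5 equiv), DIAD (1.5 equiv), THF, 0 °C → rt
Reagents that add atoms: none
Why: Intramolecular Mitsunobu etherification, a 6-exo-tet SN2 closure in which the hydrogen-bonded phenol displaces the activated benzylic oxygen with inversion, turning the (3S) carbinol into C2 (R) trans to the C3 ether, while the acetoxy group on ring B disfavours ionisation and so should keep the displacement stereospecific.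

Step 10
Reactants: 15 (2R,3R)-2-(4-acetoxy-3-methoxyphenyl)-5,7-bis(methoxymethoxy)-3-(4-methoxybenzyloxy)-6-(2-methylbut-3-en-2-yl)chroman-4-one
Product: 16 (2R,3R)-2-(4-acetoxy-3-methoxyphenyl)-3-hydroxy-5,7-bis(methoxymethoxy)-6-(2-methylbut-3-en-2-yl)chroman-4-one
Conditions: DDQ (1.5 equiv), CH2Cl2/pH 7 buffer (10:1), 0 °C → rt
Reagents that add atoms: none
Why: Oxidative cleavage of the 4-methoxybenzyl ether by DDQ (hydride abstraction, then hydrolysis of the oxocarbenium ion), which should leave the MOM ethers, the aryl acetate and the vinyl group, which has no allylic hydrogen, untouched.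

Step 11
Reactants: 16 (2R,3R)-2-(4-acetoxy-3-methoxyphenyl)-3-hydroxy-5,7-bis(methoxymethoxy)-6-(2-methylbut-3-en-2-yl)chroman-4-one
Product: 17 (2R,3R)-3,5,7-trihydroxy-2-(4-hydroxy-3-methoxyphenyl)-6-(2-methylbut-3-en-2-yl)chroman-4-one
Conditions: HCl (1.25 M in MeOH), 40 °C
Reagents that add atoms: none
Why: Acid-catalysed acetal exchange should remove both MOM ethers and acid-catalysed transesterification the aryl acetate, and since the 2,3-trans arrangement is the thermodynamically preferred one, neither stereocentre should change.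

**Compound list**

1 | 2,4,6-trihydroxyacetophenone | CC(=O)c1c(O)cc(O)cc1O | starting material
2 | 1-[2,6-dihydroxy-4-(methoxymethoxy)phenyl]ethanone | CC(=O)c1c(O)cc(OCOC)cc1O | intermediate
3 | prenyl bromide (1-bromo-3-methylbut-2-ene) | CC(C)=CCBr | starting material
4 | 1-[2-hydroxy-4-(methoxymethoxy)-6-(3-methylbut-2-enyloxy)phenyl]ethanone | CC(=O)c1c(O)cc(OCOC)cc1OCC=C(C)C | intermediate
5 | 1-[2,6-dihydroxy-4-(methoxymethoxy)-3-(2-methylbut-3-en-2-yl)phenyl]ethanone | C=CC(C)(C)c1c(OCOC)cc(O)c(C(C)=O)c1O | intermediate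
6 | 1-[2-hydroxy-4-(methoxymethoxy)-3-(2-methylbut-3-en-2-yl)-6-(triisopropylsilyloxy)phenyl]ethanone | C=CC(C)(C)c1c(OCOC)cc(O[Si](C(C)C)(C(C)C)C(C)C)c(C(C)=O)c1O | intermediate
7 | 1-[2,4-bis(methoxymethoxy)-3-(2-methylbut-3-en-2-yl)-6-(triisopropylsilyloxy)phenyl]ethanone | C=CC(C)(C)c1c(OCOC)cc(O[Si](C(C)C)(C(C)C)C(C)C)c(C(C)=O)c1OCOC | intermediate
8 | 4,4,4-trifluoro-1-[2,4-bis(methoxymethoxy)-3-(2-methylbut-3-en-2-yl)-6-(triisopropylsilyloxy)phenyl]butane-1,3-dione (not isolated) | C=CC(C)(C)c1c(OCOC)cc(O[Si](C(C)C)(C(C)C)C(C)C)c(C(=O)CC(=O)C(F)(F)F)c1OCOC | intermediate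
9 | 2-diazo-1-[2,4-bis(methoxymethoxy)-3-(2-methylbut-3-en-2-yl)-6-(triisopropylsilyloxy)phenyl]ethanone | C=CC(C)(C)c1c(OCOC)cc(O[Si](C(C)C)(C(C)C)C(C)C)c(C(=O)C=[N+]=[N-])c1OCOC | intermediate
10 | 4-methoxybenzyl alcohol | COc1ccc(CO)cc1 | starting material
11 | vanillin acetate (4-formyl-2-methoxyphenyl acetate) | CC(=O)Oc1ccc(C=O)cc1OC | starting material
12 | protic oxonium ylide from the carbenoid of 9 and alcohol 10, drawn as the enolate (not isolated) | C=CC(C)(C)c1c(OCOC)cc(O[Si](C(C)C)(C(C)C)C(C)C)c(C([O-])=C[OH+]Cc2ccc(OC)cc2)c1OCOC | intermediate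
13 | (2R,3S)-3-(4-acetoxy-3-methoxyphenyl)-3-hydroxy-2-(4-methoxybenzyloxy)-1-[2,4-bis(methoxymethoxy)-3-(2-methylbut-3-en-2-yl)-6-(triisopropylsilyloxy)phenyl]propan-1-one | C=CC(C)(C)c1c(OCOC)cc(O[Si](C(C)C)(C(C)C)C(C)C)c(c1OCOC)C(=O)[C@H](OCc1ccc(OC)cc1)[C@H](c1ccc(OC(C)=O)c(OC)c1)O | intermediate
14 | (2R,3S)-3-(4-acetoxy-3-methoxyphenyl)-3-hydroxy-1-[6-hydroxy-2,4-bis(methoxymethoxy)-3-(2-methylbut-3-en-2-yl)phenyl]-2-(4-methoxybenzyloxy)propan-1-one | C=CC(C)(C)c1c(OCOC)cc(O)c(c1OCOC)C(=O)[C@H](OCc1ccc(OC)cc1)[C@H](c1ccc(OC(C)=O)c(OC)c1)O | intermediate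
15 | (2R,3R)-2-(4-acetoxy-3-methoxyphenyl)-5,7-bis(methoxymethoxy)-3-(4-methoxybenzyloxy)-6-(2-methylbut-3-en-2-yl)chroman-4-one | C=CC(C)(C)c1c(OCOC)cc2c(c1OCOC)C(=O)[C@H](OCc1ccc(OC)cc1)[C@@H](c1ccc(OC(C)=O)c(OC)c1)O2 | intermediate
16 | (2R,3R)-2-(4-acetoxy-3-methoxyphenyl)-3-hydroxy-5,7-bis(methoxymethoxy)-6-(2-methylbut-3-en-2-yl)chroman-4-one | C=CC(C)(C)c1c(OCOC)cc2c(c1OCOC)C(=O)[C@H](O)[C@@H](c1ccc(OC(C)=O)c(OC)c1)O2 | intermediate
17 | (2R,3R)-3,5,7-trihydroxy-2-(4-hydroxy-3-methoxyphenyl)-6-(2-methylbut-3-en-2-yl)chroman-4-one | C=CC(C)(C)c1c(O)cc2c(c1O)C(=O)[C@H](O)[C@@H](c1ccc(O)c(OC)c1)O2 | target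

**Step count**

Total: 11 steps. Longest linear sequence: 11 steps (1 → 17); compounds 3, 10 and 11 are bought.

**Steps most likely to fail, with fallbacks**

1. Step 7. The aldol trapping may lose to plain O–H insertion or to attack of an ortho ether oxygen on the carbenoid, and facial control on a terminal diazoketone ylide may be poor. The fallback uses known chemistry, sets out from ketone 7 and returns to the route at 17. The lithium enolate of 7 (LiN(SiMe3)2, THF, −78 °C) is added to 3-methoxy-4-(methoxymethoxy)benzaldehyde F1 (from vanillin, MOMCl, iPr2NEt) to give the racemic β-hydroxy ketone F2. This is dehydrated in the same flask through its mesylate F3 (MsCl, Et3N, then DBU) to the E-chalcone F4. Juliá–Colonna epoxidation (poly-L-leucine, urea–H2O2, DBU, THF), a nucleophilic epoxidation that leaves the isolated vinyl group alone, should give the (2R,3S)-epoxy ketone F5. Buffered desilylation (Bu4NF, AcOH, THF, 0 °C) frees the epoxy phenol F6. Pyridinium p-toluenesulfonate in CH2Cl2 should then induce 6-endo opening of the epoxide at the benzylic carbon with inversion, giving the trans-flavanonol tris-MOM ether F7. This gives 17 under the conditions of step 11.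

2. Step 9. Under Mitsunobu conditions the β-hydroxy ketone may dehydrate by an E1cB path to the α-alkoxy enone, or the displacement may lose stereospecificity; an anti aldol from step 7 would also give the wrong ring fusion. The fallback sets out from 14 and returns at 15. Ammonia in MeOH at 0 °C removes the aryl acetate to give the free phenol F8. Catalytic diphenyl phosphate (CH2Cl2, 4 Å MS, rt) should ionise the para-hydroxybenzylic alcohol to the para-quinone methide F9. The ring A phenol adds to F9 reversibly (6-exo-trig), so the thermodynamically preferred 2,3-trans chromanone phenol F10 should form whatever the carbinol configuration was. Acetylation (Ac2O, pyridine) returns 15.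

3. Step 11. Under protic acid the vinyl group may be protonated and captured by a flanking phenol, and methanolysis of the acetate may lag behind. The fallback sets out from 16 and returns at 17. Ammonia in MeOH at 0 °C first removes the acetate, while ring A is still protected, to give the bis-MOM phenol F11. Both MOM ethers are then cleaved without a protic acid by ZnBr2 and n-PrSH (CH2Cl2, 0 °C, minutes), the thiol capturing the zinc-activated acetal carbon, to give 17.

**Further compounds**

F1 | step 7 | 3-methoxy-4-(methoxymethoxy)benzaldehyde | COCOc1ccc(C=O)cc1OC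
F2 | step 7 | racemic 3-hydroxy-3-[3-methoxy-4-(methoxymethoxy)phenyl]-1-[2,4-bis(methoxymethoxy)-3-(2-methylbut-3-en-2-yl)-6-(triisopropylsilyloxy)phenyl]propan-1-one | C=CC(C)(C)c1c(OCOC)cc(O[Si](C(C)C)(C(C)C)C(C)C)c(c1OCOC)C(=O)CC(O)c1ccc(OCOC)c(OC)c1
F3 | step 7 | racemic methanesulfonate of F2 (not isolated) | C=CC(C)(C)c1c(OCOC)cc(O[Si](C(C)C)(C(C)C)C(C)C)c(c1OCOC)C(=O)CC(OS(C)(=O)=O)c1ccc(OCOC)c(OC)c1
F4 | step 7 | (E)-3-[3-methoxy-4-(methoxymethoxy)phenyl]-1-[2,4-bis(methoxymethoxy)-3-(2-methylbut-3-en-2-yl)-6-(triisopropylsilyloxy)phenyl]prop-2-en-1-one | C=CC(C)(C)c1c(OCOC)cc(O[Si](C(C)C)(C(C)C)C(C)C)c(c1OCOC)C(=O)/C=C/c1ccc(OCOC)c(OC)c1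
F5 | step 7 | (2R,3S)-2,3-epoxy-3-[3-methoxy-4-(methoxymethoxy)phenyl]-1-[2,4-bis(methoxymethoxy)-3-(2-methylbut-3-en-2-yl)-6-(triisopropylsilyloxy)phenyl]propan-1-one | C=CC(C)(C)c1c(OCOC)cc(O[Si](C(C)C)(C(C)C)C(C)C)c(c1OCOC)C(=O)[C@@H]2O[C@H]2c3ccc(OCOC)c(OC)c3
F6 | step 7 | (2R,3S)-2,3-epoxy-1-[6-hydroxy-2,4-bis(methoxymethoxy)-3-(2-methylbut-3-en-2-yl)phenyl]-3-[3-methoxy-4-(methoxymethoxy)phenyl]propan-1-one | C=CC(C)(C)c1c(OCOC)cc(O)c(c1OCOC)C(=O)[C@@H]2O[C@H]2c3ccc(OCOC)c(OC)c3
F7 | step 7 | (2R,3R)-3-hydroxy-2-[3-methoxy-4-(methoxymethoxy)phenyl]-5,7-bis(methoxymethoxy)-6-(2-methylbut-3-en-2-yl)chroman-4-one | C=CC(C)(C)c1c(OCOC)cc2c(c1OCOC)C(=O)[C@H](O)[C@@H](c1ccc(OCOC)c(OC)c1)O2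
F8 | step 9 | (2R,3S)-3-hydroxy-3-(4-hydroxy-3-methoxyphenyl)-1-[6-hydroxy-2,4-bis(methoxymethoxy)-3-(2-methylbut-3-en-2-yl)phenyl]-2-(4-methoxybenzyloxy)propan-1-one | C=CC(C)(C)c1c(OCOC)cc(O)c(c1OCOC)C(=O)[C@H](OCc1ccc(OC)cc1)[C@H](c1ccc(O)c(OC)c1)O
F9 | step 9 | (R)-configured para-quinone methide from F8 (not isolated) | C=CC(C)(C)c1c(OCOC)cc(O)c(c1OCOC)C(=O)[C@H](OCc1ccc(OC)cc1)C=C1C=CC(=O)C(OC)=C1
F10 | step 9 | (2R,3R)-2-(4-hydroxy-3-methoxyphenyl)-5,7-bis(methoxymethoxy)-3-(4-methoxybenzyloxy)-6-(2-methylbut-3-en-2-yl)chroman-4-one | C=CC(C)(C)c1c(OCOC)cc2c(c1OCOC)C(=O)[C@H](OCc1ccc(OC)cc1)[C@@H](c1ccc(O)c(OC)c1)O2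
F11 | step 11 | (2R,3R)-3-hydroxy-2-(4-hydroxy-3-methoxyphenyl)-5,7-bis(methoxymethoxy)-6-(2-methylbut-3-en-2-yl)chroman-4-one | C=CC(C)(C)c1c(OCOC)cc2c(c1OCOC)C(=O)[C@H](O)[C@@H](c1ccc(O)c(OC)c1)O2
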